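The synthesis rests on cutting the bond between the cyclohexane CH stereocentre (C-1) and the first CH2 of the side chain (C-9 of the nonadienyl chain). The key step exploits the allyl unit made up of ring C-1, ring C-6 and the exocyclic =CH2. A ligand-controlled, copper-catalysed SN2' alkylation of achiral 1-(chloromethyl)-3,3-dimethylcyclohexene with a homoallylic alkylborane, generated in the same flask by 9-BBN hydroboration of a geraniol-derived triene, forms this bond, shifts the olefin to the exocyclic position and sets the (S)-centre in one operation. The precursors are therefore an endocyclic allylic chloride and a terminal 1,3-diene; desilylation and acylation with Meldrum's acid complete the target.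

Key step: step 8

Assumption: the sense of induction of the chiral ligand in step 8 cannot be assigned in advance for this ring-locked olefin. A pilot run shows which antipode of DTBM-SEGPHOS leads to 13.

Step 1
Reactants: 1 3-methylcyclohex-2-en-1-one
Product: 3 3,3-dimethylcyclohex-1-en-1-yl trifluoromethanesulfonate, via lithium enolate 2 (not isolated)
Conditions: Me2CuLi (MeLi, CuI), Et2O, 0 °C; then PhNTf2, THF, 0 °C to rt; aq NH4Cl work-up
Reagents that add atoms: lithium dimethylcuprate [Li+].C[Cu-]C (made in the flask from methyllithium [Li]C and CuI); N-phenylbis(trifluoromethanesulfonimide) O=S(=O)(N(c1ccccc1)S(=O)(=O)C(F)(F)F)C(F)(F)F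
Why: Conjugate addition of the Gilman cuprate to the β-methyl enone builds the gem-dimethyl carbon and leaves the enolate regiospecifically on the side of that carbon, where O-triflation fixes the double bond (cuprate 1,4-addition with enolate trapping).

Step 2
Reactants: 3 3,3-dimethylcyclohex-1-en-1-yl trifluoromethanesulfonate
Product: 4 (3,3-dimethylcyclohex-1-en-1-yl)methanol
Conditions: Bu3SnCH2OH, Pd(PPh3)4 (cat.), LiCl, 1,4-dioxane, 100 °C
Reagents that add atoms: (tributylstannyl)methanol OC[Sn](CCCC)(CCCC)CCCC
Why: Stille coupling of the enol triflate with the hydroxymethylstannane replaces OTf by CH2OH with the double bond held in place, giving the allylic alcohol in one step.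

Step 3
Reactants: 4 (3,3-dimethylcyclohex-1-en-1-yl)methanol
Product: 5 1-(chloromethyl)-3,3-dimethylcyclohex-1-ene
Conditions: PPh3, CCl4, reflux
Reagents that add atoms: carbon tetrachloride ClC(Cl)(Cl)Cl
Why: Appel chlorination displaces the oxyphosphonium of the primary allylic alcohol by chloride in SN2 fashion, a protocol that gives primary allylic chlorides without allylic transposition.

Step 4
Reactants: 6 geraniol, (2E)-3,7-dimethylocta-2,6-dien-1-ol
Product: 7 geranyl TBS ether, tert-butyl{[(2E)-3,7-dimethylocta-2,6-dien-1-yl]oxy}dimethylsilane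
Conditions: TBSCl, imidazole, DMF, rt
Reagents that add atoms: tert-butyldimethylsilyl chloride CC(C)(C)[Si](C)(C)Cl
Why: Imidazole-promoted silylation masks the allylic alcohol against the oxidants, the ylide, the borane and the alkoxide/copper system used later (silyl ether protection).

Step 5
Reactants: 7 geranyl TBS ether
Product: 8 (2E,6E)-8-[(tert-butyldimethylsilyl)oxy]-2,6-dimethylocta-2,6-dien-1-ol
Conditions: SeO2 (cat.), t-BuOOH, salicylic acid (cat.), CH2Cl2, rt
Reagents that add atoms: tert-butyl hydroperoxide CC(C)(C)OO (terminal oxidant, oxygen delivered through catalytic selenium dioxide O=[Se]=O)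
Why: Catalytic SeO2 allylic oxidation (Riley-type ene reaction followed by a [2,3]-sigmatropic shift) attacks the (E)-methyl group of the remote, more electron-rich trisubstituted olefin and gives the (E)-allylic alcohol.

Step 6
Reactants: 8 (2E,6E)-8-[(tert-butyldimethylsilyl)oxy]-2,6-dimethylocta-2,6-dien-1-ol
Product: 9 (2E,6E)-8-[(tert-butyldimethylsilyl)oxy]-2,6-dimethylocta-2,6-dienal
Conditions: MnO2, CH2Cl2, rt
Reagents that add atoms: none
Why: MnO2 oxidises only the allylic alcohol to the (E)-enal without touching the silyl ether or the olefins, and any enal already formed in step 5 converges on the same product (allylic alcohol oxidation).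

Step 7
Reactants: 9 (2E,6E)-8-[(tert-butyldimethylsilyl)oxy]-2,6-dimethylocta-2,6-dienal
Product: 10 triene, tert-butyl{[(2E,6E)-3,7-dimethylnona-2,6,8-trien-1-yl]oxy}dimethylsilane
Conditions: Ph3PCH3Br, KOtBu, THF, 0 °C; then 9, −78 to 0 °C
Reagents that add atoms: methyltriphenylphosphonium bromide C[P+](c1ccccc1)(c1ccccc1)c1ccccc1.[Br-]
Why: Wittig methylenation of the enal carbonyl gives the terminal 1,3-diene without affecting the two existing (E)-olefins.

Step 8
Reactants: 10 triene, tert-butyl{[(2E,6E)-3,7-dimethylnona-2,6,8-trien-1-yl]oxy}dimethylsilane; 5 1-(chloromethyl)-3,3-dimethylcyclohex-1-ene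
Product: 13 coupled silyl ether, tert-butyl{[(2E,6E)-9-[(1S)-2,2-dimethyl-6-methylidenecyclohexyl]-3,7-dimethylnona-2,6-dien-1-yl]oxy}dimethylsilane, via alkyl-9-BBN borane 11 (not isolated), via potassium methoxyborate 12 (not isolated)
Conditions: 9-BBN dimer, THF, 0 °C to rt; then 5, CuOTf·(toluene)0.5 (10 mol %), DTBM-SEGPHOS (10 mol %, enantiomer chosen for the configuration of 13), KOMe, 1,4-dioxane, 25 °C
Reagents that add atoms: none
Why: 9-BBN adds anti-Markovnikov to the monosubstituted terminus of the 1,3-diene of 10 only (the trisubstituted olefins and the silyl ether are inert) to give the primary homoallylic borane 11, which methoxide converts into borate 12 and which then transfers its alkyl group to the bisphosphine–copper(I) centre. The alkylcopper attacks chloride 5 in SN2' fashion at the ring CH carbon γ to chlorine, chloride leaves from the exocyclic CH2 and the olefin moves out of the ring, so the ring-CH to chain-CH2 bond, the exocyclic methylene and the stereocentre arise together. The closest known reaction type is the copper(I)/DTBM-SEGPHOS-catalysed, γ-selective enantioselective allyl–alkyl coupling of alkyl-9-BBN reagents with primary allylic chlorides, and copper-catalysed asymmetric SN2' alkylation of 1-(chloromethyl)cycloalkenes to 2-alkyl-1-methylenecycloalkanes is also established. No ring is closed. The single new stereocentre is controlled by the chiral bisphosphine on copper, which differentiates the enantiotopic faces of the achiral ring olefin; no substrate stereocentre takes part. The step needs γ- over α-attack and high facial selectivity: the neutral phosphine-bound alkylcopper of this protocol is inherently γ-selective and the ring locks the olefin in one geometry so that a single substrate conformer meets the catalyst, while the neopentyl position of the γ-carbon next to CMe2 remains the main risk.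

Step 9
Reactants: 13 coupled silyl ether
Product: 14 (2E,6E)-9-[(1S)-2,2-dimethyl-6-methylidenecyclohexyl]-3,7-dimethylnona-2,6-dien-1-ol
Conditions: TBAF, THF, 0 °C to rt
Reagents that add atoms: none
Why: Fluoride-mediated desilylation frees the primary allylic alcohol under non-acidic conditions that leave the exocyclic methylene, the (E)-olefins and the stereocentre untouched (silyl ether cleavage).

Step 10
Reactants: 14 (2E,6E)-9-[(1S)-2,2-dimethyl-6-methylidenecyclohexyl]-3,7-dimethylnona-2,6-dien-1-ol
Product: 15 target, 3-{[(2E,6E)-9-[(1S)-2,2-dimethyl-6-methylidenecyclohexyl]-3,7-dimethylnona-2,6-dien-1-yl]oxy}-3-oxopropanoic acid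
Conditions: Meldrum's acid, toluene, 90 °C
Reagents that add atoms: Meldrum's acid (2,2-dimethyl-1,3-dioxane-4,6-dione) CC1(C)OC(=O)CC(=O)O1
Why: Thermal ring-opening acylation of the alcohol by Meldrum's acid with loss of acetone gives the malonic acid half ester directly, with no base or strong acid that could move the exocyclic olefin or touch the stereocentre.

Compound list
1 | 3-methylcyclohex-2-en-1-one | CC1=CC(=O)CCC1 | starting material
2 | lithium 3,3-dimethylcyclohex-1-en-1-olate | [Li+].[O-]C1=CC(C)(C)CCC1 | intermediate (not isolated)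
3 | 3,3-dimethylcyclohex-1-en-1-yl trifluoromethanesulfonate | O=S(=O)(OC1=CC(C)(C)CCC1)C(F)(F)F | intermediate
4 | (3,3-dimethylcyclohex-1-en-1-yl)methanol | OCC1=CC(C)(C)CCC1 | intermediate
5 | 1-(chloromethyl)-3,3-dimethylcyclohex-1-ene | ClCC1=CC(C)(C)CCC1 | intermediate
6 | geraniol, (2E)-3,7-dimethylocta-2,6-dien-1-ol | CC(C)=CCC/C(C)=C/CO | starting material
7 | tert-butyl{[(2E)-3,7-dimethylocta-2,6-dien-1-yl]oxy}dimethylsilane | CC(C)=CCC/C(C)=C/CO[Si](C)(C)C(C)(C)C | intermediate
8 | (2E,6E)-8-[(tert-butyldimethylsilyl)oxy]-2,6-dimethylocta-2,6-dien-1-ol | OC/C(C)=C/CC/C(C)=C/CO[Si](C)(C)C(C)(C)C | intermediate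
9 | (2E,6E)-8-[(tert-butyldimethylsilyl)oxy]-2,6-dimethylocta-2,6-dienal | O=C/C(C)=C/CC/C(C)=C/CO[Si](C)(C)C(C)(C)C | intermediate
10 | tert-butyl{[(2E,6E)-3,7-dimethylnona-2,6,8-trien-1-yl]oxy}dimethylsilane | C=C/C(C)=C/CC/C(C)=C/CO[Si](C)(C)C(C)(C)C | intermediate
11 | 9-[(3E,7E)-9-[(tert-butyldimethylsilyl)oxy]-3,7-dimethylnona-3,7-dien-1-yl]-9-borabicyclo[3.3.1]nonane | B1(CC/C(C)=C/CC/C(C)=C/CO[Si](C)(C)C(C)(C)C)C2CCCC1CCC2 | intermediate (not isolated)
12 | potassium 9-[(3E,7E)-9-[(tert-butyldimethylsilyl)oxy]-3,7-dimethylnona-3,7-dien-1-yl]-9-methoxy-9-boranuidabicyclo[3.3.1]nonane | CO[B-]1(CC/C(C)=C/CC/C(C)=C/CO[Si](C)(C)C(C)(C)C)C2CCCC1CCC2.[K+] | intermediate (not isolated)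
13 | tert-butyl{[(2E,6E)-9-[(1S)-2,2-dimethyl-6-methylidenecyclohexyl]-3,7-dimethylnona-2,6-dien-1-yl]oxy}dimethylsilane | C=C1CCCC(C)(C)[C@@H]1CC/C(C)=C/CC/C(C)=C/CO[Si](C)(C)C(C)(C)C | intermediate
14 | (2E,6E)-9-[(1S)-2,2-dimethyl-6-methylidenecyclohexyl]-3,7-dimethylnona-2,6-dien-1-ol | C=C1CCCC(C)(C)[C@@H]1CC/C(C)=C/CC/C(C)=C/CO | intermediate
15 | 3-{[(2E,6E)-9-[(1S)-2,2-dimethyl-6-methylidenecyclohexyl]-3,7-dimethylnona-2,6-dien-1-yl]oxy}-3-oxopropanoic acid | C=C1CCCC(C)(C)[C@@H]1CC/C(C)=C/CC/C(C)=C/COC(=O)CC(=O)O | target

Total step count: 10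
Longest linear sequence: 7 steps (steps 4 to 10, from geraniol 6 to target 15); the ring branch (steps 1 to 3) joins at step 8.

Steps most likely to fail

Step 8. The alkylcopper may attack the unhindered CH2Cl carbon instead of the ring carbon next to CMe2 (loss of γ-selectivity). The ligand may also discriminate poorly between the faces of a ring-locked, β-substituted olefin (low enantioselectivity). The fallback sets out from triene 10 and chloride 5 and comes back at 13. Hydroboration as before gives borane 11, and oxidation with NaOH and H2O2 gives the homoallylic alcohol (3E,7E)-9-[(tert-butyldimethylsilyl)oxy]-3,7-dimethylnona-3,7-dien-1-ol F1. Appel bromination (CBr4, PPh3, CH2Cl2) gives {[(2E,6E)-9-bromo-3,7-dimethylnona-2,6-dien-1-yl]oxy}(tert-butyl)dimethylsilane F2. Magnesium in Et2O converts it into [(3E,7E)-9-[(tert-butyldimethylsilyl)oxy]-3,7-dimethylnona-3,7-dien-1-yl]magnesium bromide F3. This Grignard reagent is added slowly to 5 with catalytic copper(I) thiophene-2-carboxylate and a chiral biphenol-derived phosphoramidite ligand (antipode chosen by pilot run) in CH2Cl2 at −78 °C to give 13. This is the copper-catalysed asymmetric SN2' alkylation established for 1-(chloromethyl)cycloalkenes; the harder magnesium cuprate reacts by oxidative addition at the γ-carbon at low temperature.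

Step 2. Transfer of the hydroxymethyl group from tin may be slow, so that butyl transfer or reduction of the triflate competes and conversion stays low. The fallback sets out from triflate 3 and comes back at 4. Palladium-catalysed methoxycarbonylation (Pd(OAc)2, dppp, CO, MeOH, Et3N, DMF, 60 °C) gives methyl 3,3-dimethylcyclohex-1-ene-1-carboxylate F4, and DIBAL-H in CH2Cl2 at −78 °C reduces it to 4.

Step 5. The allylic oxidation may stall at partial conversion, over-oxidise or attack other allylic positions, which erodes the material balance. The fallback sets out from 7 and comes back at enal 9, bypassing 8 and step 6. NBS in aqueous THF at 0 °C gives the terminal bromohydrin (6E)-3-bromo-8-[(tert-butyldimethylsilyl)oxy]-2,6-dimethyloct-6-en-2-ol F5. K2CO3 in MeOH closes it to the epoxide tert-butyl{[(2E)-5-(3,3-dimethyloxiran-2-yl)-3-methylpent-2-en-1-yl]oxy}dimethylsilane F6. Periodic acid in THF/Et2O cleaves the epoxide to (4E)-6-[(tert-butyldimethylsilyl)oxy]-4-methylhex-4-enal F7. Wittig olefination with the stabilised ylide 2-(triphenylphosphoranylidene)propanal in toluene at 80 °C then gives the (E)-enal 9.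

Further compounds
F1 | step 8 | (3E,7E)-9-[(tert-butyldimethylsilyl)oxy]-3,7-dimethylnona-3,7-dien-1-ol | OCC/C(C)=C/CC/C(C)=C/CO[Si](C)(C)C(C)(C)C
F2 | step 8 | {[(2E,6E)-9-bromo-3,7-dimethylnona-2,6-dien-1-yl]oxy}(tert-butyl)dimethylsilane | BrCC/C(C)=C/CC/C(C)=C/CO[Si](C)(C)C(C)(C)C
F3 | step 8 | [(3E,7E)-9-[(tert-butyldimethylsilyl)oxy]-3,7-dimethylnona-3,7-dien-1-yl]magnesium bromide | Br[Mg]CC/C(C)=C/CC/C(C)=C/CO[Si](C)(C)C(C)(C)C
F4 | step 2 | methyl 3,3-dimethylcyclohex-1-ene-1-carboxylate | COC(=O)C1=CC(C)(C)CCC1
F5 | step 5 | (6E)-3-bromo-8-[(tert-butyldimethylsilyl)oxy]-2,6-dimethyloct-6-en-2-ol (racemic) | CC(C)(O)C(Br)CC/C(C)=C/CO[Si](C)(C)C(C)(C)C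
F6 | step 5 | tert-butyl{[(2E)-5-(3,3-dimethyloxiran-2-yl)-3-methylpent-2-en-1-yl]oxy}dimethylsilane (racemic) | CC1(C)OC1CC/C(C)=C/CO[Si](C)(C)C(C)(C)C
F7 | step 5 | (4E)-6-[(tert-butyldimethylsilyl)oxy]-4-methylhex-4-enal | O=CCC/C(C)=C/CO[Si](C)(C)C(C)(C)C
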